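Reckon by hand what this flask holds at its end before running anything.

| flask | solid substrate | reagent | remark | time |
|---|---|---|---|---|
| epsilon | 0.25 M | 0.63 M | run made earlier |  |
| beta | 0.25 M | 0.99 M | run made earlier |  |
| flask | 0.25 M | 0.450 M |  | 5.0 d |

| run | time / d | target / % | solid product / % |
|---|---|---|---|
| epsilon | 0.250 | 36.5 | 24.7 |
| epsilon | 0.833 | 80.5 | 69.6 |
| epsilon | 1.25 | 90.4 | 78.3 |
| epsilon | 2.00 | 93.2 | 83.4 |
| epsilon | 3.00 | 95.4 | 81.4 |
| epsilon | 4.00 | 96.9 | 83.1 |
| beta | 0.333 | 65.2 | 55.2 |
| beta | 0.500 | 84.1 | 71.4 |
| beta | 0.833 | 92.7 | 78.9 |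
| beta | 1.67 | 95.9 | 82.6 |
| beta | 2.50 | 94.3 | 85.6 |
| beta | 4.00 | 93.7 | 84.6 |

(readings scatter by 1 percentage point)
- target and solid product together at 5.0 d, in percent of the solid substrate charged
- concentration of dissolved substrate in solution at 5.0 d, in percent of saturation
- amounts and yields of target count solid product too
- given per volume of solution although it is solid: solid substrate, solid product
- at the start none of the solid substrate is in solution
- dissolved substrate means what is dissolved; the solid is not counted in it

I assumed one reagent per substrate consumed, with solid substrate as the limiting reagent (0.25 M against 0.450 M). The excess of reagent over substrate then holds in each flask. Once the solid has gone, the ratio of reagent to unreacted substrate should grow as exp(k × excess × time), a pseudo-first-order tail. I read unreacted substrate as the gap below the late target level.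

Late level: 95.1%
Epsilon ratio: 10.9 at 0.833 d, 31.9 at 1.25 d
So k = 6.77 L mol⁻¹ d⁻¹
Delay from dissolving, epsilon run: 0.263 d
Early dissolved substrate, taken as saturation: 0.0923 M

The weak link was k, since the epsilon gap at 1.25 d is 4.7 percentage points against a scatter of 1 point. I reforged it from the beta run, which has a different excess:

Beta ratio: 10.4 at 0.333 d, 119 at 0.833 d
So k = 6.59 L mol⁻¹ d⁻¹; mean 6.68 L mol⁻¹ d⁻¹

My carried quantity is the tail constant, k times the excess, for this flask:

Tail constant: 1.34 d⁻¹
Unreacted substrate at 5.0 d: 0.198 mM
I committed to 95.0% and 0.215% of saturation.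

The forecast said 95% (90% to 98%) and 10% (1% to 60%), holding that “dissolution barely feeds the solution”.

The flask gave 94.7% and 0.355%.

    solid substrate ⇌ dissolved substrate, rate k1*(cs1 - [dissolved substrate]) while solid is left; crystals form when [dissolved substrate] > cs1 (solubility = 0.180 M, k = 2.02 × 10⁻⁴ s⁻¹)
    dissolved substrate + reagent → target (k = 6.10 × 10⁻⁵ L mol⁻¹ s⁻¹)
    solid product ⇌ target, rate k3*(cs3 - [target]) while solid is left; crystals form when [target] > cs3 (solubility = 28.0 mM, k = 0.00646 s⁻¹)
    target ⇌ isomer of the product (K = 0.449, k = 7.92 × 10⁻⁶ s⁻¹)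

At 5.0 d the flask held 94.7% target beside 5.03% isomer of the product. My unreacted substrate, 0.0792% of the charge, lay below its 0.256%, with 1.34 d⁻¹ standing in an exponent of 6.35. For the same flask stopped at 30 h, the tail constant gives a ratio of 6.73, so 14.0% of the substrate unreacted. That neighbouring flask held 16% unreacted, with target at 79.9% and reagent at 53% of its own charge.

The numbers in the tables are simulated on assumed constants.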